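## The problem

- The target has four rings. Hydroquinone ring A is fused to five-membered ring C, whose three sp3 carbons are Ca (quaternary, prenyl-bearing), Cb (quaternary, aryl-bearing) and Cc (benzylic CH). The Ca–Cb bond is shared with ring B, a cyclohex-2-ene-1,4-dione. Cb and Cc are also spanned by a CH2–C(CH3)=CH bridge (ring D), so rings C and D form a bicyclo[3.2.1]octene with Ca as the one-carbon bridge.
- There are three contiguous stereocentres (Ca S, Cb R, Cc R), two of them vicinal quaternary carbons. The bridge forces its two ends to be cis on ring C. The SMILES places both ring-B carbonyl carbons on one face of ring C and prenyl on the face of the bridge.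
- Only one element is therefore independent: the absolute configuration at Ca together with a cis B/C fusion. Cb follows from the fusion and Cc from the tether.
- The hydroquinone is air-sensitive and a ligand for Lewis acids. The enedione is a Michael acceptor and easily reduced. The prenyl and ring-D alkenes are trisubstituted and acid-sensitive.
- The hard bonds are Ca–Cb (quaternary to quaternary) and the Cc–CH= bond, which must place the ring-D double bond next to Cc and not next to Cb.
- The enabling feature: the two carbonyl carbons of ring B sit on the adjacent carbons Ca and Cb, and Ca–Cb is at the same time the C2–C3 bond of an indan-1-one whose C1 is Cc. Ring B is thus the (4+2) adduct of a 2-prenylindenone and a 1,4-dioxygenated butadiene.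

## Retrosynthesis

**25 ⇒ 23.** The two phenolic O–H groups are traced to methyl ethers. Methyl ethers come with the commercial indanone 7, survive every base and Lewis acid on the way, and keep the arene electron-rich enough to carry a benzylic cation. The forward step must remove them without acid strong enough to attack the alkenes, which points to oxidative demethylation through quinone 24 and immediate re-reduction.

**23 ⇒ 22.** The Cc–CH= bond of ring D is cut, leaving a benzylic silyl ether at Cc and a Z-vinylsilane on Cb. Cutting here, and not at Cb–CH2, means Cc needs no controlled configuration beforehand: a planar benzylic cation can only be reached by the tether from the face on which Cb holds it. The silicon fixes the double bond next to Cc, which a simple methallyl terminator would not do. The precursor 22 has lost the bridged ring and one stereocentre.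

**22 ⇒ 20 + 6.** The Cb–CH2 bond is cut to the enedione 20 and the allylic bromide 6. In 20 the Cb–H is the only enolisable position (benzylic and α to a ketone). The B/C fusion can only stay cis if the electrophile enters syn to prenyl, which is the target configuration. The forward reaction has to form a quaternary carbon next to another one, the most demanding bond of the route after the key step.

**20 ⇒ 16 (through 19, 18, 17).** No skeletal bond is cut. The enedione is the oxidised form of a cis-ene-1,4-diol (19), itself a diacetate (18). The silyloxy group at Cc comes from the ketone of 16 by reduction (17) and silylation. The ketone is reduced before the acetates are touched, because a triketone would be open to retro-Claisen cleavage. The carbinol is silylated so that no β-alkoxy ketone can undergo retro-aldol cleavage in step 12.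

**16 ⇒ 14 + 15.** Ring B is opened at the bonds from Ca and Cb to the two acetoxy-bearing carbons, giving indenone 14 and the symmetrical diene 15. This removes one ring, two skeletal bonds and four stereocentres at once, and both partners are flat and simple. The forward reaction must deliver the cis fusion (automatic for a suprafacial addition) and one enantioface of the indenone.

**14 ⇒ 7 + 10 (through 12, 9).** The prenyl group is cut from C2 and the C2=C3 double bond is traced to a selenoxide elimination. Selenium is put on first (9), so that the prenylation meets a single α-hydrogen and selenium bromide never meets the prenyl alkene.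

**6 ⇒ 1 (through 5, 3).** The bromide comes from the allylic alcohol 5 and this from the Z-iodide 3. Carbometallation of propargyl alcohol 1 sets the Z geometry, and it is carried through with retention.

## Roads not taken

**Alternative 1:** The cut removes both bonds from ring A to the cage (aryl–Cb and aryl–Cc) and treats ring A as cyclohexane-1,4-dione A1. In the forward key step an enolate of A1 would add to the unsubstituted β-carbon (Cc) of the cross-conjugated dienone A2. The enolate on the neighbouring α-carbon would then add to the ring-fusion β-carbon (Cb), closing ring C and giving cage A3.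
- Merits: the bicyclo[3.2.1] core and both ring-A bonds arise in one operation from a cheap partner, and no benzylic cation is needed late. In this respect it is better than the chosen plan.
- Weak points: the second addition must create quaternary Cb at a fully substituted β-carbon beside quaternary Ca. The face is set only by the difference between prenyl and a ring methylene on Ca.
- A3 is also far from the target. The bridge ketone has two nearly equivalent α-methylenes, so the position of the ring-D alkene is not secured. Ring A must be dehydrogenated and ring B deprotected, oxidised and dehydrogenated in the presence of two other dicarbonyl units.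
- Against this the chosen plan sets an arene present from the first step, an alkene position fixed by silicon and far fewer redox steps after the key step.

**Alternative 2:** The cut removes Ca–Cb and the ring-B bond from the carbon that becomes the Cb-side carbonyl to the neighbouring CH=. In the forward key step the enolate at Ca of precursor A4 would add to the nitroalkene carbon Cb, closing ring C. The nitronate would then add to the β-methoxy enone and expel methoxide, closing ring B, to give A5. A nitro-to-ketone conversion then leads into the same end-game as the chosen route.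
- Merits: the vicinal quaternary bond is made intramolecularly and the ring-D side chain sits on Cb from the outset. The intermolecular alkylation of a hindered enolate (step 12 here) is avoided, and on this point the alternative is the better one.
- Weak points: A4 is a long acyclic assembly. A β,β-disubstituted nitroalkene is a poor and reversible acceptor. The enolate at Ca carries a β-silyloxy group on Cc and can eliminate it.
- The only source of asymmetry is the carbinol at Cc, which must relay to Ca by 1,2-induction and is later destroyed. The Nef-type step also has to work on a hindered secondary nitro group beside an enone.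
- The chosen plan sets Ca directly in a concerted, catalyst-controlled step from two simple partners and is shorter.

**Alternative 3:** The cut removes the Ca–Cc bond. In the forward key step the silyl ketene acetal of δ-lactone A6 would rearrange through a boat transition state (Ireland–Claisen ring contraction). The tertiary allylic C–O bond breaks and Ca–Cc forms, giving cyclohexene acid A7 with quaternary Ca, aryl-bearing Cc and the ring-D alkene in place.
- Merits: the alkene position is fixed by the sigmatropic shift as securely as by the vinylsilane here. Chirality transfer from a carbinol to Ca and Cc is arguably more predictable than a catalytic enantioselective cycloaddition on a new substrate.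
- Weak points: after A7 the aryl–Cb bond (quaternary, bridging) is still to be made. Ring B must then be built from a hindered acid and a masked aldehyde with two further carbons and several oxidation-state changes on a congested cage. A6 itself needs a tertiary allylic carbinol of defined configuration.
- The chosen plan closes ring B and sets Ca in one convergent step and needs only one further skeletal bond before the final ring closure.

Key step: step 7

Assumption 1: one enantiomer of the oxazaborolidinium is taken to expose the indenone face that leads to 16; it is identified by a test reaction.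

Assumption 2: hydride is taken to enter C9 of 16 from the prenyl side (anti to the acetoxy-bearing C1), giving the carbinol configuration drawn for 17 to 22; this centre is destroyed in step 13, so either epimer serves.

## Route

Step 1
Reactants: 1 prop-2-yn-1-ol
Product: 3 (Z)-3-iodo-2-methylprop-2-en-1-ol, via alkenylmagnesium alkoxide 2 (not isolated)
Conditions: MeMgBr (2.5 equiv), CuI (10 mol %), THF, −20 °C → rt; then I2, −78 → 0 °C; aq NH4Cl
Reagents that add atoms: methylmagnesium bromide, C[Mg]Br; iodine, II
Why: Copper-catalysed anti-carbomagnesiation of the propargylic alkoxide delivers methyl to C2 and holds magnesium on C3 in a five-membered chelate, cis to CH2O; iodinolysis with retention gives the Z-iodide.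

Step 2
Reactants: 3 (Z)-3-iodo-2-methylprop-2-en-1-ol
Product: 5 (Z)-2-methyl-3-(trimethylsilyl)prop-2-en-1-ol, via trimethylsilyl ether 4 (not isolated)
Conditions: n-BuLi (1.05 equiv), THF, −78 °C; Me3SiCl (1.05 equiv), −78 → 0 °C; then t-BuLi (2.1 equiv), −78 → −20 °C; H2O
Reagents that add atoms: chlorotrimethylsilane, C[Si](C)(C)Cl
Why: O-silylation, iodine–lithium exchange with retention of alkene geometry and 1,4-O→C silyl migration (retro-Brook rearrangement) of the cis-disposed alkenyllithium place silicon cis to CH2OH.

Step 3
Reactants: 5 (Z)-2-methyl-3-(trimethylsilyl)prop-2-en-1-ol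
Product: 6 (Z)-(3-bromo-2-methylprop-1-en-1-yl)trimethylsilane
Conditions: CBr4, PPh3, CH2Cl2, 0 °C
Reagents that add atoms: carbon tetrabromide, BrC(Br)(Br)Br
Why: Appel reaction, an SN2 displacement at the primary allylic carbon under neutral conditions that leave the vinylsilane and its Z geometry intact.

Step 4
Reactants: 7 4,7-dimethoxyindan-1-one
Product: 9 4,7-dimethoxy-2-(phenylselanyl)indan-1-one (racemic), via lithium enolate 8 (not isolated)
Conditions: LiN(iPr)2 (1.1 equiv), THF, −78 °C; PhSeBr (1.1 equiv), −78 °C
Reagents that add atoms: benzeneselenenyl bromide, Br[Se]c1ccccc1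
Why: α-Selenenylation of the kinetic lithium enolate; fast addition at −78 °C limits proton exchange and double selenenylation, and the new centre is of no consequence.

Step 5
Reactants: 9 4,7-dimethoxy-2-(phenylselanyl)indan-1-one; 10 1-bromo-3-methylbut-2-ene (prenyl bromide)
Product: 12 4,7-dimethoxy-2-(3-methylbut-2-en-1-yl)-2-(phenylselanyl)indan-1-one (racemic), via lithium enolate 11 (not isolated)
Conditions: LiN(iPr)2 (1.1 equiv), THF, −78 °C; 10 (1.3 equiv), DMPU, −78 → 0 °C
Reagents that add atoms: none
Why: SN2 alkylation of an α-seleno ketone enolate by a primary allylic bromide; the single remaining α-hydrogen excludes over-alkylation, and the racemic quaternary centre is lost in step 6.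

Step 6
Reactants: 12 4,7-dimethoxy-2-(3-methylbut-2-en-1-yl)-2-(phenylselanyl)indan-1-one
Product: 14 4,7-dimethoxy-2-(3-methylbut-2-en-1-yl)-1H-inden-1-one, via selenoxide 13 (not isolated)
Conditions: mCPBA (1.05 equiv), CH2Cl2, −78 °C; then iPr2NH, −78 → 0 °C
Reagents that add atoms: none
Why: Selenide oxidation at −78 °C is far faster than epoxidation of the prenyl alkene, and the selenoxide undergoes syn-elimination on warming; the benzylic ring C3–H, held syn-periplanar to C–Se in the flat five-membered ring, is expected to be taken in preference to the side-chain CH2, and the amine keeps PhSeOH from adding back.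

Step 7
Reactants: 14 4,7-dimethoxy-2-(3-methylbut-2-en-1-yl)-1H-inden-1-one; 15 (1E,3E)-buta-1,3-diene-1,4-diyl diacetate
Product: 16 (1R,4S,4aR,9aS)-5,8-dimethoxy-9a-(3-methylbut-2-en-1-yl)-9-oxo-4,4a,9,9a-tetrahydro-1H-fluorene-1,4-diyl diacetate
Conditions: 15 (3 equiv), 1-(2-methylphenyl)-3,3-diphenyltetrahydro-1H,3H-pyrrolo[1,2-c][1,3,2]oxazaborole (C24H24BNO, 20 mol %, the enantiomer that delivers 16) protonated by HN(SO2CF3)2 (18 mol %), CH2Cl2, −78 → −20 °C; Et3N quench
Reagents that add atoms: none
Why: A concerted but asynchronous normal-demand (4+2) cycloaddition joins the boron-activated C2=C3 bond of 14 to the termini of 15; the bond to the β-carbon C3 leads and the bond to the α-carbon C2, which becomes the quaternary centre, lags, so the prenyl group is tolerated. The closest known reaction type is the oxazaborolidinium-catalysed Diels–Alder addition of cyclic enones and quinones to oxygenated dienes, together with thermal and Lewis-acid additions of 1,4-diacyloxybutadienes and of indenones. Ring B closes in the cycloaddition mode, both σ-bonds forming suprafacially on each partner, which makes the six–five fusion cis by necessity. C9a and C4a are thus fixed relative to each other by the ring-bound cis alkene, and their absolute sense by the catalyst, which binds the only ketone and screens one face of the flat indenone. C1 and C4 follow from the E,E geometry of 15 (acetates mutually cis) and from the endo transition state, in which the diene lies under the carbonyl and arene and away from prenyl (acetates syn to C9 and C4b). The step needs enantioface selectivity above all, since C1 and C4 are erased in step 11 and the symmetrical diene raises no regiochemical question; endo selectivity only serves to give a single diastereomer. Strain makes the indenone a reactive dienophile, and the acetoxy diene, unlike a silyloxy diene, survives the strong Lewis acid.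

Step 8
Reactants: 16 (1R,4S,4aR,9aS)-5,8-dimethoxy-9a-(3-methylbut-2-en-1-yl)-9-oxo-4,4a,9,9a-tetrahydro-1H-fluorene-1,4-diyl diacetate
Product: 17 (1R,4S,4aS,9R,9aR)-9-hydroxy-5,8-dimethoxy-9a-(3-methylbut-2-en-1-yl)-4,4a,9,9a-tetrahydro-1H-fluorene-1,4-diyl diacetate
Conditions: NaBH4, CeCl3·7H2O, MeOH, −40 → 0 °C
Reagents that add atoms: none
Why: Luche reduction takes the hindered aryl ketone quickly under nearly neutral conditions, so the allylic acetates are neither cleaved nor shifted; hydride is expected from the prenyl side, away from the acetoxy-bearing C1 (assumption 2).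

Step 9
Reactants: 17 (1R,4S,4aS,9R,9aR)-9-hydroxy-5,8-dimethoxy-9a-(3-methylbut-2-en-1-yl)-4,4a,9,9a-tetrahydro-1H-fluorene-1,4-diyl diacetate
Product: 18 (1R,4S,4aS,9R,9aS)-9-[(tert-butyldimethylsilyl)oxy]-5,8-dimethoxy-9a-(3-methylbut-2-en-1-yl)-4,4a,9,9a-tetrahydro-1H-fluorene-1,4-diyl diacetate
Conditions: t-BuMe2SiOTf (1.5 equiv), 2,6-lutidine, CH2Cl2, −78 → 0 °C
Reagents that add atoms: tert-butyldimethylsilyl trifluoromethanesulfonate, CC(C)(C)[Si](C)(C)OS(=O)(=O)C(F)(F)F
Why: Silyl triflate and a hindered base silylate the crowded secondary benzylic alcohol; the ether blocks retro-aldol cleavage later and is the latent leaving group for step 13.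

Step 10
Reactants: 18 (1R,4S,4aS,9R,9aS)-9-[(tert-butyldimethylsilyl)oxy]-5,8-dimethoxy-9a-(3-methylbut-2-en-1-yl)-4,4a,9,9a-tetrahydro-1H-fluorene-1,4-diyl diacetate
Product: 19 (1R,4S,4aS,9R,9aS)-9-[(tert-butyldimethylsilyl)oxy]-5,8-dimethoxy-9a-(3-methylbut-2-en-1-yl)-4,4a,9,9a-tetrahydro-1H-fluorene-1,4-diol
Conditions: i-Bu2AlH (5 equiv), CH2Cl2, −78 °C; aq KNaC4H4O6 (potassium sodium tartrate)
Reagents that add atoms: none
Why: Reductive cleavage of the two acetates by the aluminium hydride gives the cis-ene-1,4-diol without a free alkoxide in protic base, which avoids 1,3-migration of the silyl group from O9 to O1; alkenes and silyl ether are inert.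

Step 11
Reactants: 19 (1R,4S,4aS,9R,9aS)-9-[(tert-butyldimethylsilyl)oxy]-5,8-dimethoxy-9a-(3-methylbut-2-en-1-yl)-4,4a,9,9a-tetrahydro-1H-fluorene-1,4-diol
Product: 20 (4aR,9S,9aR)-9-[(tert-butyldimethylsilyl)oxy]-5,8-dimethoxy-9a-(3-methylbut-2-en-1-yl)-9,9a-dihydro-1H-fluorene-1,4(4aH)-dione
Conditions: Dess–Martin periodinane (3 equiv), NaHCO3, CH2Cl2, 0 °C → rt
Reagents that add atoms: none
Why: Dess–Martin oxidation of both secondary allylic alcohols gives the ene-1,4-dione under buffered, non-basic conditions; C1 and C4 cease to be stereocentres, and C4a–H stays cis because the cis six–five fusion is the stable one.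

Step 12
Reactants: 20 (4aR,9S,9aR)-9-[(tert-butyldimethylsilyl)oxy]-5,8-dimethoxy-9a-(3-methylbut-2-en-1-yl)-9,9a-dihydro-1H-fluorene-1,4(4aH)-dione; 6 (Z)-(3-bromo-2-methylprop-1-en-1-yl)trimethylsilane
Product: 22 (4aR,9S,9aR)-9-[(tert-butyldimethylsilyl)oxy]-5,8-dimethoxy-9a-(3-methylbut-2-en-1-yl)-4a-[(2Z)-2-methyl-3-(trimethylsilyl)prop-2-en-1-yl]-9,9a-dihydro-1H-fluorene-1,4(4aH)-dione, via potassium enolate 21 (not isolated)
Conditions: KN(SiMe3)2 (1.05 equiv), THF, −78 °C, 20 added to the base; then 6 (1.5 equiv), −78 → 0 °C
Reagents that add atoms: none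
Why: Deprotonation at the only enolisable position (C4a–H, benzylic and α-keto) and SN2 alkylation of the enolate by the allylic bromide; the electrophile must enter syn to prenyl and anti to C1 to keep the six–five fusion cis, which is the target configuration at Cb, and inverse addition keeps enolate and free enedione apart.

Step 13
Reactants: 22 (4aR,9S,9aR)-9-[(tert-butyldimethylsilyl)oxy]-5,8-dimethoxy-9a-(3-methylbut-2-en-1-yl)-4a-[(2Z)-2-methyl-3-(trimethylsilyl)prop-2-en-1-yl]-9,9a-dihydro-1H-fluorene-1,4(4aH)-dione
Product: 23 (4aR,9R,9aS)-5,8-dimethoxy-11-methyl-9a-(3-methylbut-2-en-1-yl)-9,9a-dihydro-4aH-9,4a-prop[1]enofluorene-1,4-dione (bridge C10H=C11(CH3)–C12H2 from C9 to C4a)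
Conditions: Me3SiOTf (0.5 equiv), 2,6-di-tert-butyl-4-methylpyridine (0.6 equiv), CH2Cl2, −78 → −20 °C
Reagents that add atoms: none
Why: Silyl-transfer activation of the benzylic silyl ether releases a cation stabilised by the ortho-methoxy arene, and the Z-vinylsilane held on the same face by C4a attacks through its silicon-bearing carbon (6-endo vinylsilane-terminated cation cyclisation); the β-silyl cation loses Me3Si+ with retention, placing the double bond next to C9 and regenerating Me3SiOTf, while the tether dictates the C9 configuration and the quaternary C9a rules out elimination.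

Step 14
Reactants: 23 (4aR,9R,9aS)-5,8-dimethoxy-11-methyl-9a-(3-methylbut-2-en-1-yl)-9,9a-dihydro-4aH-9,4a-prop[1]enofluorene-1,4-dione
Product: 25 (4aR,9R,9aS)-5,8-dihydroxy-11-methyl-9a-(3-methylbut-2-en-1-yl)-9,9a-dihydro-4aH-9,4a-prop[1]enofluorene-1,4-dione (the target), via quinone 24 (not isolated)
Conditions: (NH4)2Ce(NO3)6 (2.5 equiv), MeCN/H2O, 0 °C; then aq Na2S2O4, EtOAc, 0 °C, brief contact
Reagents that add atoms: water, O
Why: Oxidative demethylation of the 1,4-dimethoxyarene by tetravalent cerium gives the p-quinone, whose carbonyl oxygens come from water, and dithionite then reduces the quinone, by far the best electron acceptor present, to the hydroquinone; no stereocentre is touched, and the non-enolisable enedione and the two trisubstituted alkenes are expected to survive the short, cold treatment.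

## Compound list

1 | prop-2-yn-1-ol | C#CCO | starting material
2 | bromomagnesium (Z)-3-(bromomagnesio)-2-methylprop-2-en-1-olate | Br[Mg]OC/C(C)=C\[Mg]Br | intermediate
3 | (Z)-3-iodo-2-methylprop-2-en-1-ol | OC/C(C)=C\I | intermediate
4 | (Z)-[(3-iodo-2-methylprop-2-en-1-yl)oxy]trimethylsilane | C[Si](C)(C)OC/C(C)=C\I | intermediate
5 | (Z)-2-methyl-3-(trimethylsilyl)prop-2-en-1-ol | OC/C(C)=C\[Si](C)(C)C | intermediate
6 | (Z)-(3-bromo-2-methylprop-1-en-1-yl)trimethylsilane | BrC/C(C)=C\[Si](C)(C)C | intermediate
7 | 4,7-dimethoxyindan-1-one | COc1ccc(OC)c2C(=O)CCc12 | starting material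
8 | lithium 4,7-dimethoxy-1H-inden-3-olate (enolate of 7) | [Li]OC1=CCc2c(OC)ccc(OC)c12 | intermediate
9 | 4,7-dimethoxy-2-(phenylselanyl)indan-1-one (racemic) | COc1ccc(OC)c2C(=O)C([Se]c3ccccc3)Cc12 | intermediate
10 | 1-bromo-3-methylbut-2-ene (prenyl bromide) | CC(C)=CCBr | starting material
11 | lithium 4,7-dimethoxy-2-(phenylselanyl)-1H-inden-3-olate (enolate of 9) | [Li]OC1=C([Se]c2ccccc2)Cc2c(OC)ccc(OC)c12 | intermediate
12 | 4,7-dimethoxy-2-(3-methylbut-2-en-1-yl)-2-(phenylselanyl)indan-1-one (racemic) | CC(C)=CCC1([Se]c2ccccc2)Cc2c(OC)ccc(OC)c2C1=O | intermediate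
13 | 4,7-dimethoxy-2-(3-methylbut-2-en-1-yl)-2-(phenylseleninyl)indan-1-one | CC(C)=CCC1([Se](=O)c2ccccc2)Cc2c(OC)ccc(OC)c2C1=O | intermediate
14 | 4,7-dimethoxy-2-(3-methylbut-2-en-1-yl)-1H-inden-1-one | CC(C)=CCC1=Cc2c(OC)ccc(OC)c2C1=O | intermediate
15 | (1E,3E)-buta-1,3-diene-1,4-diyl diacetate | CC(=O)O/C=C/C=C/OC(C)=O | starting material
16 | (1R,4S,4aR,9aS)-5,8-dimethoxy-9a-(3-methylbut-2-en-1-yl)-9-oxo-4,4a,9,9a-tetrahydro-1H-fluorene-1,4-diyl diacetate (cis-fused; both acetates anti to prenyl) | CC(C)=CC[C@@]12[C@H](OC(C)=O)C=C[C@H](OC(C)=O)[C@@H]1c1c(OC)ccc(OC)c1C2=O | intermediate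
17 | (1R,4S,4aS,9R,9aR)-9-hydroxy-5,8-dimethoxy-9a-(3-methylbut-2-en-1-yl)-4,4a,9,9a-tetrahydro-1H-fluorene-1,4-diyl diacetate | CC(C)=CC[C@@]12[C@H](OC(C)=O)C=C[C@H](OC(C)=O)[C@@H]1c1c(OC)ccc(OC)c1[C@@H]2O | intermediate
18 | (1R,4S,4aS,9R,9aS)-9-[(tert-butyldimethylsilyl)oxy]-5,8-dimethoxy-9a-(3-methylbut-2-en-1-yl)-4,4a,9,9a-tetrahydro-1H-fluorene-1,4-diyl diacetate | CC(C)=CC[C@@]12[C@H](OC(C)=O)C=C[C@H](OC(C)=O)[C@@H]1c1c(OC)ccc(OC)c1[C@@H]2O[Si](C)(C)C(C)(C)C | intermediate
19 | (1R,4S,4aS,9R,9aS)-9-[(tert-butyldimethylsilyl)oxy]-5,8-dimethoxy-9a-(3-methylbut-2-en-1-yl)-4,4a,9,9a-tetrahydro-1H-fluorene-1,4-diol | CC(C)=CC[C@@]12[C@H](O)C=C[C@H](O)[C@@H]1c1c(OC)ccc(OC)c1[C@@H]2O[Si](C)(C)C(C)(C)C | intermediate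
20 | (4aR,9S,9aR)-9-[(tert-butyldimethylsilyl)oxy]-5,8-dimethoxy-9a-(3-methylbut-2-en-1-yl)-9,9a-dihydro-1H-fluorene-1,4(4aH)-dione | CC(C)=CC[C@@]12C(=O)C=CC(=O)[C@@H]1c1c(OC)ccc(OC)c1[C@@H]2O[Si](C)(C)C(C)(C)C | intermediate
21 | potassium C4–C4a enolate of 20 | CC(C)=CC[C@@]12C(=O)C=CC([O-])=C1c1c(OC)ccc(OC)c1[C@@H]2O[Si](C)(C)C(C)(C)C.[K+] | intermediate
22 | (4aR,9S,9aR)-9-[(tert-butyldimethylsilyl)oxy]-5,8-dimethoxy-9a-(3-methylbut-2-en-1-yl)-4a-[(2Z)-2-methyl-3-(trimethylsilyl)prop-2-en-1-yl]-9,9a-dihydro-1H-fluorene-1,4(4aH)-dione | CC(C)=CC[C@@]12C(=O)C=CC(=O)[C@]1(C/C(C)=C\[Si](C)(C)C)c1c(OC)ccc(OC)c1[C@@H]2O[Si](C)(C)C(C)(C)C | intermediate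
23 | (4aR,9R,9aS)-5,8-dimethoxy-11-methyl-9a-(3-methylbut-2-en-1-yl)-9,9a-dihydro-4aH-9,4a-prop[1]enofluorene-1,4-dione | CC(C)=CC[C@@]12C(=O)C=CC(=O)[C@@]13CC(C)=C[C@@H]2c1c(OC)ccc(OC)c13 | intermediate
24 | (4aS,9R,9aS)-11-methyl-9a-(3-methylbut-2-en-1-yl)-9,9a-dihydro-4aH-9,4a-prop[1]enofluorene-1,4,5,8-tetrone | CC(C)=CC[C@@]12C(=O)C=CC(=O)[C@@]13CC(C)=C[C@@H]2C2=C3C(=O)C=CC2=O | intermediate
25 | (4aR,9R,9aS)-5,8-dihydroxy-11-methyl-9a-(3-methylbut-2-en-1-yl)-9,9a-dihydro-4aH-9,4a-prop[1]enofluorene-1,4-dione | CC(C)=CC[C@@]12C(=O)C=CC(=O)[C@@]13CC(C)=C[C@@H]2c1c(O)ccc(O)c13 | target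

## Step count and risks

Total: 14 steps. Longest linear sequence: 11 steps (steps 4 to 14, from 7 to 25). Bromide 6 is made in 3 steps (1 to 3) and enters at step 12.

**Step 7 (key step).** The bulky boron cation may bind poorly to a carbonyl flanked by the peri-methoxy group and the C2 substituent. The indenone also lacks the α-vinyl hydrogen that usually organises such complexes. The result could be slow turnover, poor facial discrimination, or acid-induced ionisation of the allylic acetates of the product on prolonged exposure. The fallback gives up catalysis for resolution. Indenone 14 and diene 15 are combined without catalyst in toluene at 90–110 °C (or at about 10 kbar at room temperature). Suprafacial addition still gives the cis-fused endo adduct, now as 16 together with the mirror-image adduct F1. The two are separated on a chiral stationary phase, and the route is rejoined at 16.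

**Step 12.** The enolate carbon lies between the quaternary C9a and the arene. C-alkylation may therefore be slow, so that O-alkylation or conjugate addition of the enolate to unreacted enedione takes over. The fallback changes the electrophile from an SN2 partner to a π-allyl complex. Alcohol 5 is converted with methyl chloroformate and pyridine into the methyl carbonate F2. F2 is then combined with 20 and Pd(PPh3)4 (zerovalent palladium) in THF (Tsuji–Trost allylation). The methoxide set free generates the enolate in low concentration. Attack is expected at the CH2 terminus remote from silicon, and any O-allyl material is re-ionised and funnelled to carbon. The route is rejoined at 22. Partial loss of the Z geometry through syn–anti exchange of the allyl complex would have to be checked, since the E isomer should cyclise more slowly.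

**Step 13.** Ionisation may fail, because the ether oxygen is crowded and the cation lies β to a carbonyl. Alternatively, traces of triflic acid may protodesilylate the vinylsilane or protonate the prenyl alkene before the ring closes. The fallback changes the cation precursor. The silyl ether of 22 is removed with HF·pyridine in THF to give the free benzylic alcohol F3. Acidic fluoride is used because a free alkoxide could undergo retro-aldol cleavage. F3 is ionised directly with BF3·OEt2 in CH2Cl2 at −78 °C in the presence of the hindered pyridine, and the route is rejoined at 23.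

**Step 6.** The syn-elimination may take a hydrogen from the allylic CH2 of the prenyl group instead of the ring, giving the exocyclic dienone. The fallback forms the ring double bond before the prenyl group is present. Selenide 9 is oxidised (mCPBA, −78 °C, then iPr2NH) to 4,7-dimethoxy-1H-inden-1-one F4, where only ring hydrogens are available. F4 is iodinated at C2 with I2 and pyridine to 2-iodo-4,7-dimethoxy-1H-inden-1-one F5. Stille coupling of F5 with tributyl(3-methylbut-2-en-1-yl)stannane (Pd2(dba)3, AsPh3, CuI, DMF) then gives 14.

**Step 14.** Tetravalent cerium may attack the electron-rich trisubstituted alkenes, or dithionite may reduce the enedione double bond as well as the quinone. The fallback avoids the redox pair. The ethers of 23 are cleaved by Lewis-acid dealkylation with BCl3 and Bu4NI in CH2Cl2 at −78 °C, and the route is rejoined directly at 25 (no new compound, F0).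

## Further compounds

F1 | step 7 | (1S,4R,4aS,9aR)-5,8-dimethoxy-9a-(3-methylbut-2-en-1-yl)-9-oxo-4,4a,9,9a-tetrahydro-1H-fluorene-1,4-diyl diacetate (enantiomer of 16) | CC(C)=CC[C@]12[C@@H](OC(C)=O)C=C[C@@H](OC(C)=O)[C@H]1c1c(OC)ccc(OC)c1C2=O
F2 | step 12 | methyl (Z)-2-methyl-3-(trimethylsilyl)prop-2-en-1-yl carbonate | COC(=O)OC/C(C)=C\[Si](C)(C)C
F3 | step 13 | (4aR,9S,9aR)-9-hydroxy-5,8-dimethoxy-9a-(3-methylbut-2-en-1-yl)-4a-[(2Z)-2-methyl-3-(trimethylsilyl)prop-2-en-1-yl]-9,9a-dihydro-1H-fluorene-1,4(4aH)-dione | CC(C)=CC[C@@]12C(=O)C=CC(=O)[C@]1(C/C(C)=C\[Si](C)(C)C)c1c(OC)ccc(OC)c1[C@@H]2O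
F4 | step 6 | 4,7-dimethoxy-1H-inden-1-one | COc1ccc(OC)c2C(=O)C=Cc12
F5 | step 6 | 2-iodo-4,7-dimethoxy-1H-inden-1-one | COc1ccc(OC)c2C(=O)C(I)=Cc12
F0 | step 14 | none | none
A1 | alternative 1 | cyclohexane-1,4-dione | O=C1CCC(=O)CC1
A2 | alternative 1 | 8-(tert-butyldimethylsilyloxy)-5,5-(ethylenedioxy)-4a-(3-methylbut-2-en-1-yl)-5,6,7,8-tetrahydronaphthalen-2(4aH)-one (cross-conjugated dienone) | CC(C)=CC[C@@]12C3(OCCO3)CC[C@H](O[Si](C)(C)C(C)(C)C)C1=CC(=O)C=C2
A3 | alternative 1 | bicyclo[3.2.1]octanone cage with ring B as ketal and silyl ether and ring A as a fused cyclohexane-1,4-dione | CC(C)=CC[C@@]12C3(OCCO3)CC[C@H](O[Si](C)(C)C(C)(C)C)[C@@]14CC(=O)C[C@@H]2[C@@H]2C(=O)CCC(=O)[C@@H]24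
A4 | alternative 2 | aryl-linked β-methoxy enone and β,β-disubstituted nitroalkene (Ca epimers, nitroalkene geometry open) | CC(C)=CCC(C(=O)/C=C/OC)[C@@H](O[Si](C)(C)C(C)(C)C)c1c(OC)ccc(OC)c1C(C\C(C)=C/[Si](C)(C)C)=C[N+](=O)[O-]
A5 | alternative 2 | cis-fused tricycle with quaternary Ca and Cb, enone and nitro group in ring B | CC(C)=CC[C@@]12C(=O)C=C[C@H]([N+](=O)[O-])[C@]1(C\C(C)=C/[Si](C)(C)C)c1c(OC)ccc(OC)c1[C@@H]2O[Si](C)(C)C(C)(C)C
A6 | alternative 3 | δ-lactone with tertiary allylic C–O bond, E-styryl group, dithianyl and prenyl substituents (Ca epimers) | O=C1C(CC=C(C)C)[C@H](C2SCCCS2)C[C@@](C)(/C=C/c2c(OC)ccc(OC)c2Br)O1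
A7 | alternative 3 | cyclohexene acid with quaternary Ca, aryl-bearing Cc and the methyl alkene in place | OC(=O)[C@]1(CC=C(C)C)[C@H](C2SCCCS2)CC(C)=C[C@@H]1c1c(OC)ccc(OC)c1Br
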